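The cyclohex-2-ene-1,4-dione ring is traced back to a cyclohexene whose C3 and C6 carry acetoxy groups, and this ring is cut across C1–C6 and C2–C3 into (E,E)-1,4-diacetoxybutadiene (C3–C6) and a 1,1-disubstituted alkene (C1=C2). One enantioselective Diels–Alder reaction under a triflimide-activated chiral oxazaborolidine closes the six-membered carbocycle and sets the quaternary carbon C1 at once; the formyl carbon later becomes the CH2 of the CH2CO2Me arm. The dienophile is a 2-alkylacrolein carrying the complete C20 side chain, whose anti 12,13-diol travels as a bis(triethylsilyl) ether, a group that tolerates the cationic boron acid and leaves under mild acid.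

Key step: step 11

Assumption: the established facial models are taken to hold, i.e. the (R)-SEGPHOS iridium catalyst adds to the Re face of enal 3 (step 2) and the oxazaborolidinium from (S)-α,α-diphenylprolinol exposes the Si face at the α-carbon of 13 (step 11); both catalysts exist in either mirror-image form, so the antipode would be taken if a sense proved opposite.

Locants: ring atoms are numbered as in the target (C1 quaternary, C2 CH2, C3, C4=C5, C6); side-chain locants start at the carbon attached to C1.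

Step 1
Reactants: 1 (2E,6E)-farnesyl acetate
Product: 2 (2E,6E,10E)-12-hydroxy-3,7,11-trimethyldodeca-2,6,10-trien-1-yl acetate
Conditions: SeO2 (0.1 equiv), t-BuOOH (70% aq., 3 equiv), salicylic acid (0.1 equiv), CH2Cl2, 0 °C to rt; run to partial conversion, recover 1
Reagents that add atoms: tert-butyl hydroperoxide, CC(C)(C)OO (net oxygen source, relayed through selenium dioxide, O=[Se]=O)
Why: Riley-type allylic oxidation (ene reaction of SeO2, then [2,3]-sigmatropic shift) hydroxylates the (E)-methyl of the terminal, most electron-rich isopropylidene, the 2,3-alkene being deactivated by the allylic acetate; no stereocentre is formed and the (10E)-geometry follows from the mechanism.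

Step 2
Reactants: 2 (2E,6E,10E)-12-hydroxy-3,7,11-trimethyldodeca-2,6,10-trien-1-yl acetate
Product: 4 (2E,6E,10E,12S,13R)-13-(benzoyloxy)-12-hydroxy-3,7,11-trimethylpentadeca-2,6,10,14-tetraen-1-yl acetate, via 12-oxo enal 3 (not isolated)
Conditions: [Ir(cod)Cl]2 (2.5 mol%), (R)-SEGPHOS (5 mol%), 4-cyano-3-nitrobenzoic acid (10 mol%), K3PO4 (1 equiv), prop-2-ene-1,1-diyl dibenzoate (2 equiv), THF, 90 °C, sealed tube
Reagents that add atoms: prop-2-ene-1,1-diyl dibenzoate, C=CC(OC(=O)c1ccccc1)OC(=O)c1ccccc1 (one step from acrolein and benzoic anhydride)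
Why: Iridium-catalysed transfer-hydrogenative carbonyl (α-acyloxy)allylation: the catalyst dehydrogenates 2 to enal 3, ionises the gem-dibenzoate to an (E)-σ-(benzoyloxy)allyl iridium species and adds it through a closed chair transition state, which fixes the anti relationship, while (R)-SEGPHOS directs attack to the Re face of the aldehyde (12S, therefore 13R); the hindered trisubstituted allylic acetate at C1 should ionise far more slowly than the gem-dibenzoate.

Step 3
Reactants: 4 (2E,6E,10E,12S,13R)-13-(benzoyloxy)-12-hydroxy-3,7,11-trimethylpentadeca-2,6,10,14-tetraen-1-yl acetate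
Product: 5 (2E,6E,10E,12S,13R)-13-(benzoyloxy)-12-hydroxy-3,7,11,15-tetramethylhexadeca-2,6,10,14-tetraen-1-yl acetate
Conditions: second-generation Grubbs catalyst, (H2IMes)(PCy3)Cl2Ru=CHPh (5 mol%), 2-methylbut-2-ene/CH2Cl2 (1:1), 35 °C
Reagents that add atoms: 2-methylbut-2-ene, CC=C(C)C
Why: Olefin cross-metathesis with an excess of a trisubstituted partner converts the only monosubstituted alkene into the isopropylidene terminus, the trisubstituted chain alkenes being poor substrates for the ruthenium alkylidene at this temperature; no stereocentre is involved.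

Step 4
Reactants: 5 (2E,6E,10E,12S,13R)-13-(benzoyloxy)-12-hydroxy-3,7,11,15-tetramethylhexadeca-2,6,10,14-tetraen-1-yl acetate
Product: 6 (2E,6E,10E,12S,13R)-3,7,11,15-tetramethylhexadeca-2,6,10,14-tetraene-1,12,13-triol
Conditions: K2CO3 (0.5 equiv), MeOH, rt
Reagents that add atoms: none
Why: Base-catalysed transesterification removes the acetate and the benzoate together without breaking a C–O bond at C12 or C13, so the anti-diol configuration is retained.

Step 5
Reactants: 6 (2E,6E,10E,12S,13R)-3,7,11,15-tetramethylhexadeca-2,6,10,14-tetraene-1,12,13-triol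
Product: 7 1,12,13-tris(triethylsilyl) ether of triol 6
Conditions: TESCl (4 equiv), imidazole (6 equiv), DMAP (cat.), DMF, 0 °C to rt
Reagents that add atoms: chlorotriethylsilane, CC[Si](Cl)(CC)CC
Why: Exhaustive silylation with TESCl/imidazole is routine and avoids any need to distinguish the two secondary allylic hydroxyls.

Step 6
Reactants: 7 1,12,13-tris(triethylsilyl) ether of triol 6
Product: 8 (2E,6E,10E,12S,13R)-3,7,11,15-tetramethyl-12,13-bis(triethylsilyloxy)hexadeca-2,6,10,14-tetraen-1-ol
Conditions: PPTS (0.1 equiv), MeOH/CH2Cl2 (1:3), −10 to 0 °C, stopped when 7 is consumed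
Reagents that add atoms: none
Why: Acid-catalysed methanolysis of silyl ethers is governed by steric access, so the primary allylic triethylsilyl ether should be cleaved well before the two mutually shielding secondary ones.

Step 7
Reactants: 8 (2E,6E,10E,12S,13R)-3,7,11,15-tetramethyl-12,13-bis(triethylsilyloxy)hexadeca-2,6,10,14-tetraen-1-ol
Product: 9 (2E,6E,10E,12S,13R)-1-bromo-3,7,11,15-tetramethyl-12,13-bis(triethylsilyloxy)hexadeca-2,6,10,14-tetraene
Conditions: CBr4 (1.3 equiv), PPh3 (1.4 equiv), CH2Cl2, −20 to 0 °C; used crude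
Reagents that add atoms: tetrabromomethane, BrC(Br)(Br)Br
Why: Appel bromination proceeds by SN2 displacement of the alkoxyphosphonium at the primary allylic carbon under neutral conditions, which preserves the (2E)-geometry and the silyl ethers.

Step 8
Reactants: 9 (2E,6E,10E,12S,13R)-1-bromo-3,7,11,15-tetramethyl-12,13-bis(triethylsilyloxy)hexadeca-2,6,10,14-tetraene
Product: 10 (4E,8E,12E,14S,15R)-5,9,13,17-tetramethyl-14,15-bis(triethylsilyloxy)octadeca-4,8,12,16-tetraenenitrile
Conditions: MeCN (6 equiv), n-BuLi (5 equiv), THF, −78 °C, 30 min; then 9, −78 to −40 °C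
Reagents that add atoms: acetonitrile, CC#N
Why: SN2 alkylation of lithioacetonitrile by a primary allylic bromide is a standard two-carbon homologation of prenyl-type halides, the excess of the small nucleophile suppressing dialkylation and the low temperature disfavouring SN2′ attack at the fully substituted alkene carbon.

Step 9
Reactants: 10 (4E,8E,12E,14S,15R)-5,9,13,17-tetramethyl-14,15-bis(triethylsilyloxy)octadeca-4,8,12,16-tetraenenitrile
Product: 12 (4E,8E,12E,14S,15R)-5,9,13,17-tetramethyl-14,15-bis(triethylsilyloxy)octadeca-4,8,12,16-tetraenal, via N-aluminated aldimine 11 (not isolated)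
Conditions: i-Bu2AlH (1.3 equiv), CH2Cl2, −78 °C; then MeOH, aq. KNaC4H4O6 (potassium sodium tartrate), rt
Reagents that add atoms: water, O
Why: Partial reduction of a nitrile with i-Bu2AlH stops at the N-aluminated aldimine, which is hydrolysed on work-up to the aldehyde without over-reduction and without loss of the silyl ethers.

Step 10
Reactants: 12 (4E,8E,12E,14S,15R)-5,9,13,17-tetramethyl-14,15-bis(triethylsilyloxy)octadeca-4,8,12,16-tetraenal
Product: 13 (4E,8E,12E,14S,15R)-5,9,13,17-tetramethyl-2-methylidene-14,15-bis(triethylsilyloxy)octadeca-4,8,12,16-tetraenal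
Conditions: 37% aq. CH2O (1.2 equiv), pyrrolidine (10 mol%), propionic acid (10 mol%), i-PrOH/THF, 45 °C
Reagents that add atoms: formaldehyde, C=O
Why: Amine-catalysed α-methylenation of an aldehyde (Mannich condensation with formaldehyde, then elimination of the amine) installs the 1,1-disubstituted alkene; the product has no α-hydrogen and is used promptly to avoid polymerisation.

Step 11
Reactants: 13 (4E,8E,12E,14S,15R)-5,9,13,17-tetramethyl-2-methylidene-14,15-bis(triethylsilyloxy)octadeca-4,8,12,16-tetraenal; 14 (1E,3E)-buta-1,3-diene-1,4-diyl diacetate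
Product: 15 (1S,3R,6R)-1-formyl-1-[(2E,6E,10E,12S,13R)-3,7,11,15-tetramethyl-12,13-bis(triethylsilyloxy)hexadeca-2,6,10,14-tetraen-1-yl]cyclohex-4-ene-3,6-diyl diacetate (CHO and both OAc on one face)
Conditions: oxazaborolidine from (S)-α,α-diphenylprolinol and o-tolylboronic acid (0.24 equiv), Tf2NH (0.20 equiv), CH2Cl2, −25 °C, 10 min; then 13 (1 equiv), 14 (3 equiv), −78 to −20 °C
Reagents that add atoms: none
Why: The boron cation binds the formyl oxygen of 13 syn to the formyl hydrogen, which is held against the ring oxygen of the catalyst, so that the s-trans enal lies over one phenyl group, and diene 14 then adds to the LUMO-lowered alkene in a concerted, asynchronous, suprafacial [4+2] cycloaddition that forms C1–C6 and C2–C3. The closest known reaction type is the cationic oxazaborolidine-catalysed Diels–Alder reaction of 2-alkylacroleins with acyclic 1-oxygenated butadienes. The six-membered ring is closed by intermolecular [4π+2π] annulation, both σ-bonds being made in the same step, so no tethered ring-closure mode is involved. C1 is controlled by the catalyst, whose phenyl group covers the Re face of the α-carbon so that the diene bonds on the Si face (1S in 15, the arrangement that becomes 1R in the target); C3 and C6 are controlled by the (E,E)-geometry of the diene (mutually cis) and by the endo preference of the formyl group (cis to CHO), and both are erased in step 14. Only π-facial selectivity at the dienophile is required, since the identical ends of the diene exclude regioisomers and any exo adduct converges on the same enedione; the substrate secures it through the 2-alkylacrolein motif, the best substrate class for this catalyst, and through silyl ethers that are too hindered to compete with the aldehyde for boron.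

Step 12
Reactants: 15 (1S,3R,6R)-1-formyl-1-[(2E,6E,10E,12S,13R)-3,7,11,15-tetramethyl-12,13-bis(triethylsilyloxy)hexadeca-2,6,10,14-tetraen-1-yl]cyclohex-4-ene-3,6-diyl diacetate
Product: 16 (1R,3R,6R)-1-(2-methoxyethenyl)-1-[(2E,6E,10E,12S,13R)-3,7,11,15-tetramethyl-12,13-bis(triethylsilyloxy)hexadeca-2,6,10,14-tetraen-1-yl]cyclohex-4-ene-3,6-diyl diacetate (E/Z mixture at the enol ether)
Conditions: MeOCH2PPh3Cl (3 equiv), KN(SiMe3)2 (2.8 equiv), THF, 0 °C; then 15, −78 to 0 °C
Reagents that add atoms: (methoxymethyl)triphenylphosphonium chloride, COC[P+](c1ccccc1)(c1ccccc1)c1ccccc1.[Cl-]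
Why: Wittig methoxymethylenation of the neopentyl aldehyde, which has no α-hydrogen and therefore can neither epimerise nor lose acetate by β-elimination, masks the future carboxyl carbon as an enol ether before the acetates are removed, so a β-hydroxy aldehyde prone to retro-aldol cleavage is never formed.

Step 13
Reactants: 16 (1R,3R,6R)-1-(2-methoxyethenyl)-1-[(2E,6E,10E,12S,13R)-3,7,11,15-tetramethyl-12,13-bis(triethylsilyloxy)hexadeca-2,6,10,14-tetraen-1-yl]cyclohex-4-ene-3,6-diyl diacetate
Product: 17 (1R,3R,6R)-1-(2-methoxyethenyl)-1-[(2E,6E,10E,12S,13R)-3,7,11,15-tetramethyl-12,13-bis(triethylsilyloxy)hexadeca-2,6,10,14-tetraen-1-yl]cyclohex-4-ene-3,6-diol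
Conditions: K2CO3 (0.3 equiv), MeOH, 0 °C to rt
Reagents that add atoms: none
Why: Base-catalysed methanolysis cleaves both acetates while the enol ether and the secondary silyl ethers are stable to K2CO3/MeOH, and with the side arm still an enol ether the C6 hydroxyl cannot lactonise.

Step 14
Reactants: 17 (1R,3R,6R)-1-(2-methoxyethenyl)-1-[(2E,6E,10E,12S,13R)-3,7,11,15-tetramethyl-12,13-bis(triethylsilyloxy)hexadeca-2,6,10,14-tetraen-1-yl]cyclohex-4-ene-3,6-diol
Product: 18 (1R)-1-(2-methoxyethenyl)-1-[(2E,6E,10E,12S,13R)-3,7,11,15-tetramethyl-12,13-bis(triethylsilyloxy)hexadeca-2,6,10,14-tetraen-1-yl]cyclohex-4-ene-3,6-dione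
Conditions: activated MnO2 (30 equiv), CH2Cl2, rt
Reagents that add atoms: none
Why: MnO2 oxidises allylic alcohols selectively under neutral conditions, converting both ring carbinols into the enedione and thereby erasing C3 and C6, while the quaternary C1 blocks tautomerisation to a hydroquinone and the enol ether survives.

Step 15
Reactants: 18 (1R)-1-(2-methoxyethenyl)-1-[(2E,6E,10E,12S,13R)-3,7,11,15-tetramethyl-12,13-bis(triethylsilyloxy)hexadeca-2,6,10,14-tetraen-1-yl]cyclohex-4-ene-3,6-dione
Product: 19 2-[(1S)-1-[(2E,6E,10E,12S,13R)-12,13-dihydroxy-3,7,11,15-tetramethylhexadeca-2,6,10,14-tetraen-1-yl]-3,6-dioxocyclohex-4-en-1-yl]acetaldehyde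
Conditions: 1 M aq. HCl/THF (1:4), 0 °C to rt; neutralised with NaHCO3 and used crude at once
Reagents that add atoms: water, O
Why: Specific-acid hydrolysis of the enol ether (C-protonation, hydration, loss of methanol) and acidic cleavage of the two secondary triethylsilyl ethers occur in one mild operation, and the quaternary C1, which bears no hydrogen, cannot epimerise.

Step 16
Reactants: 19 2-[(1S)-1-[(2E,6E,10E,12S,13R)-12,13-dihydroxy-3,7,11,15-tetramethylhexadeca-2,6,10,14-tetraen-1-yl]-3,6-dioxocyclohex-4-en-1-yl]acetaldehyde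
Product: 20 2-[(1R)-1-[(2E,6E,10E,12S,13R)-12,13-dihydroxy-3,7,11,15-tetramethylhexadeca-2,6,10,14-tetraen-1-yl]-3,6-dioxocyclohex-4-en-1-yl]acetic acid
Conditions: NaClO2 (3 equiv), NaH2PO4 (4 equiv), 2-methylbut-2-ene (30 equiv), t-BuOH/H2O (4:1), 0 °C
Reagents that add atoms: sodium chlorite, [Na+].[O-]Cl=O
Why: Pinnick chlorite oxidation converts the aliphatic aldehyde into the acid at buffered pH with 2-methylbut-2-ene scavenging the hypochlorous acid, conditions expected to leave the trisubstituted alkenes, the allylic diol and the enedione untouched.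

Step 17
Reactants: 20 2-[(1R)-1-[(2E,6E,10E,12S,13R)-12,13-dihydroxy-3,7,11,15-tetramethylhexadeca-2,6,10,14-tetraen-1-yl]-3,6-dioxocyclohex-4-en-1-yl]acetic acid
Product: 21 methyl 2-[(1R)-1-[(2E,6E,10E,12S,13R)-12,13-dihydroxy-3,7,11,15-tetramethylhexadeca-2,6,10,14-tetraen-1-yl]-3,6-dioxocyclohex-4-en-1-yl]acetate (CNP0122011.2)
Conditions: MeI (3 equiv), KHCO3 (2 equiv), DMF, rt
Reagents that add atoms: iodomethane, CI
Why: SN2 O-methylation of the carboxylate with iodomethane under bicarbonate, a base too weak to enolise the enedione, gives the methyl ester without the dipolar cycloaddition that a diazoalkane could undergo with the electron-poor ring alkene.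

Compound list

1 | (2E,6E)-farnesyl acetate | CC(=O)OC/C=C(\C)CC/C=C(\C)CCC=C(C)C | starting material
2 | (2E,6E,10E)-12-hydroxy-3,7,11-trimethyldodeca-2,6,10-trien-1-yl acetate | CC(=O)OC/C=C(\C)CC/C=C(\C)CC/C=C(\C)CO | intermediate
3 | (2E,6E,10E)-3,7,11-trimethyl-12-oxododeca-2,6,10-trien-1-yl acetate (12-oxo enal, not isolated) | CC(=O)OC/C=C(\C)CC/C=C(\C)CC/C=C(\C)C=O | intermediate
4 | (2E,6E,10E,12S,13R)-13-(benzoyloxy)-12-hydroxy-3,7,11-trimethylpentadeca-2,6,10,14-tetraen-1-yl acetate | CC(=O)OC/C=C(\C)CC/C=C(\C)CC/C=C(\C)[C@H](O)[C@H](OC(=O)c1ccccc1)C=C | intermediate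
5 | (2E,6E,10E,12S,13R)-13-(benzoyloxy)-12-hydroxy-3,7,11,15-tetramethylhexadeca-2,6,10,14-tetraen-1-yl acetate | CC(=O)OC/C=C(\C)CC/C=C(\C)CC/C=C(\C)[C@H](O)[C@H](OC(=O)c1ccccc1)C=C(C)C | intermediate
6 | (2E,6E,10E,12S,13R)-3,7,11,15-tetramethylhexadeca-2,6,10,14-tetraene-1,12,13-triol | OC/C=C(\C)CC/C=C(\C)CC/C=C(\C)[C@H](O)[C@H](O)C=C(C)C | intermediate
7 | 1,12,13-tris(triethylsilyl) ether of triol 6 | CC[Si](CC)(CC)OC/C=C(\C)CC/C=C(\C)CC/C=C(\C)[C@H](O[Si](CC)(CC)CC)[C@H](O[Si](CC)(CC)CC)C=C(C)C | intermediate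
8 | (2E,6E,10E,12S,13R)-3,7,11,15-tetramethyl-12,13-bis(triethylsilyloxy)hexadeca-2,6,10,14-tetraen-1-ol | OC/C=C(\C)CC/C=C(\C)CC/C=C(\C)[C@H](O[Si](CC)(CC)CC)[C@H](O[Si](CC)(CC)CC)C=C(C)C | intermediate
9 | (2E,6E,10E,12S,13R)-1-bromo-3,7,11,15-tetramethyl-12,13-bis(triethylsilyloxy)hexadeca-2,6,10,14-tetraene | BrC/C=C(\C)CC/C=C(\C)CC/C=C(\C)[C@H](O[Si](CC)(CC)CC)[C@H](O[Si](CC)(CC)CC)C=C(C)C | intermediate
10 | (4E,8E,12E,14S,15R)-5,9,13,17-tetramethyl-14,15-bis(triethylsilyloxy)octadeca-4,8,12,16-tetraenenitrile | N#CCC/C=C(\C)CC/C=C(\C)CC/C=C(\C)[C@H](O[Si](CC)(CC)CC)[C@H](O[Si](CC)(CC)CC)C=C(C)C | intermediate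
11 | N-(diisobutylalumino) aldimine of aldehyde 12 (not isolated) | CC(C)C[Al](CC(C)C)N=CCC/C=C(\C)CC/C=C(\C)CC/C=C(\C)[C@H](O[Si](CC)(CC)CC)[C@H](O[Si](CC)(CC)CC)C=C(C)C | intermediate
12 | (4E,8E,12E,14S,15R)-5,9,13,17-tetramethyl-14,15-bis(triethylsilyloxy)octadeca-4,8,12,16-tetraenal | O=CCC/C=C(\C)CC/C=C(\C)CC/C=C(\C)[C@H](O[Si](CC)(CC)CC)[C@H](O[Si](CC)(CC)CC)C=C(C)C | intermediate
13 | (4E,8E,12E,14S,15R)-5,9,13,17-tetramethyl-2-methylidene-14,15-bis(triethylsilyloxy)octadeca-4,8,12,16-tetraenal (dienophile) | O=CC(=C)C/C=C(\C)CC/C=C(\C)CC/C=C(\C)[C@H](O[Si](CC)(CC)CC)[C@H](O[Si](CC)(CC)CC)C=C(C)C | intermediate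
14 | (1E,3E)-buta-1,3-diene-1,4-diyl diacetate | CC(=O)O/C=C/C=C/OC(C)=O | starting material
15 | (1S,3R,6R)-1-formyl-1-[(2E,6E,10E,12S,13R)-3,7,11,15-tetramethyl-12,13-bis(triethylsilyloxy)hexadeca-2,6,10,14-tetraen-1-yl]cyclohex-4-ene-3,6-diyl diacetate (all-cis adduct) | O=C[C@@]1(C/C=C(\C)CC/C=C(\C)CC/C=C(\C)[C@H](O[Si](CC)(CC)CC)[C@H](O[Si](CC)(CC)CC)C=C(C)C)C[C@@H](OC(C)=O)C=C[C@H]1OC(C)=O | intermediate
16 | (1R,3R,6R)-1-(2-methoxyethenyl)-1-[side chain as in 15]cyclohex-4-ene-3,6-diyl diacetate (E/Z mixture at the enol ether) | COC=C[C@@]1(C/C=C(\C)CC/C=C(\C)CC/C=C(\C)[C@H](O[Si](CC)(CC)CC)[C@H](O[Si](CC)(CC)CC)C=C(C)C)C[C@@H](OC(C)=O)C=C[C@H]1OC(C)=O | intermediate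
17 | (1R,3R,6R)-1-(2-methoxyethenyl)-1-[side chain as in 15]cyclohex-4-ene-3,6-diol | COC=C[C@@]1(C/C=C(\C)CC/C=C(\C)CC/C=C(\C)[C@H](O[Si](CC)(CC)CC)[C@H](O[Si](CC)(CC)CC)C=C(C)C)C[C@@H](O)C=C[C@H]1O | intermediate
18 | (1R)-1-(2-methoxyethenyl)-1-[side chain as in 15]cyclohex-4-ene-3,6-dione | COC=C[C@@]1(C/C=C(\C)CC/C=C(\C)CC/C=C(\C)[C@H](O[Si](CC)(CC)CC)[C@H](O[Si](CC)(CC)CC)C=C(C)C)CC(=O)C=CC1=O | intermediate
19 | 2-[(1S)-1-[(2E,6E,10E,12S,13R)-12,13-dihydroxy-3,7,11,15-tetramethylhexadeca-2,6,10,14-tetraen-1-yl]-3,6-dioxocyclohex-4-en-1-yl]acetaldehyde | O=CC[C@@]1(C/C=C(\C)CC/C=C(\C)CC/C=C(\C)[C@H](O)[C@H](O)C=C(C)C)CC(=O)C=CC1=O | intermediate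
20 | 2-[(1R)-1-[(2E,6E,10E,12S,13R)-12,13-dihydroxy-3,7,11,15-tetramethylhexadeca-2,6,10,14-tetraen-1-yl]-3,6-dioxocyclohex-4-en-1-yl]acetic acid | OC(=O)C[C@@]1(C/C=C(\C)CC/C=C(\C)CC/C=C(\C)[C@H](O)[C@H](O)C=C(C)C)CC(=O)C=CC1=O | intermediate
21 | methyl 2-[(1R)-1-[(2E,6E,10E,12S,13R)-12,13-dihydroxy-3,7,11,15-tetramethylhexadeca-2,6,10,14-tetraen-1-yl]-3,6-dioxocyclohex-4-en-1-yl]acetate | COC(=O)C[C@@]1(C/C=C(\C)CC/C=C(\C)CC/C=C(\C)[C@H](O)[C@H](O)C=C(C)C)CC(=O)C=CC1=O | target

Total step count: 17. Longest linear sequence: 17 steps (1 to 21); diene 14 is used as purchased in step 11.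

Steps most likely to fail

Step 11. What may go wrong: competition of the diene's ester carbonyls with the aldehyde for boron, slow cycloaddition of a diene substituted at both ends, ionisation of the allylic acetates of the adduct by the cationic acid, or erosion of facial control at the higher temperature then needed. Fallback: the second ring oxygen would be introduced after the cycloaddition instead of with it. Setting out from 13, the same catalyst would be used with commercial (E)-1-acetoxybuta-1,3-diene, a more reactive and regiochemically biased diene of the established class, to give the 6-acetoxy adduct F1 (ortho regiochemistry, C1 as in 15). Wittig methoxymethylenation would give the enol ether F2, K2CO3/MeOH the allylic alcohol F3, and MnO2 the cyclohex-4-en-6-one F4. Because C1 is quaternary, KOt-Bu can deprotonate only C3; trapping of this dienolate with O2 in the presence of P(OEt)3 would give the 3-hydroxy enone F5, which MnO2 would oxidise to enedione 18, where the route is rejoined.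

Step 2. What may go wrong: ionisation of the C1 allylic acetate by the iridium catalyst, redox isomerisation of the allylic alcohol to a saturated aldehyde, or insufficient anti and facial control with this α-branched enal. Fallback: a stoichiometric chiral boron reagent would replace the catalysis. Setting out from 2, MnO2 would give enal 3. The (E)-γ-[(diisopropylamino)dimethylsilyl]allyl-diisopinocampheylborane (from allyl(diisopropylamino)dimethylsilane, n-BuLi/TMEDA, the appropriate enantiomer of B-methoxydiisopinocampheylborane and BF3·OEt2) would add through a chair transition state to give the anti β-hydroxy allylsilane F6. Tamao–Fleming oxidation (H2O2, KF, KHCO3), which proceeds with retention, would give the anti diol F7; cross-metathesis with 2-methylbut-2-ene would give the isopropylidene diol F8; K2CO3/MeOH would return triol 6, where the route is rejoined.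

Step 15. What may go wrong: acid-promoted ionisation and allylic transposition of the prenyl-type carbinol, or slow hydrolysis of the hindered enol ether that forces harsher acid. Fallback: aqueous acid would be avoided. Setting out from 18, buffered pyridinium chlorochromate (C5H5NH[CrO3Cl], NaOAc, CH2Cl2) would oxidise the enol ether directly to the bis-silylated methyl ester F9, a known oxidation of enol ethers to esters. HF·pyridine buffered with pyridine in THF would then remove both silyl groups and give target 21, so that steps 16 and 17 are bypassed as well.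

Further compounds

F1 | step 11 | 6-acetoxy-1-[side chain as in 15]cyclohex-4-ene-1-carbaldehyde (OAc cis to CHO, C1 as in 15) | O=C[C@@]1(C/C=C(\C)CC/C=C(\C)CC/C=C(\C)[C@H](O[Si](CC)(CC)CC)[C@H](O[Si](CC)(CC)CC)C=C(C)C)CCC=C[C@H]1OC(C)=O
F2 | step 11 | 1-(2-methoxyethenyl)-1-[side chain as in 15]cyclohex-4-en-6-yl acetate | COC=C[C@@]1(C/C=C(\C)CC/C=C(\C)CC/C=C(\C)[C@H](O[Si](CC)(CC)CC)[C@H](O[Si](CC)(CC)CC)C=C(C)C)CCC=C[C@H]1OC(C)=O
F3 | step 11 | 1-(2-methoxyethenyl)-1-[side chain as in 15]cyclohex-4-en-6-ol | COC=C[C@@]1(C/C=C(\C)CC/C=C(\C)CC/C=C(\C)[C@H](O[Si](CC)(CC)CC)[C@H](O[Si](CC)(CC)CC)C=C(C)C)CCC=C[C@H]1O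
F4 | step 11 | 1-(2-methoxyethenyl)-1-[side chain as in 15]cyclohex-4-en-6-one | COC=C[C@@]1(C/C=C(\C)CC/C=C(\C)CC/C=C(\C)[C@H](O[Si](CC)(CC)CC)[C@H](O[Si](CC)(CC)CC)C=C(C)C)CCC=CC1=O
F5 | step 11 | 3-hydroxy-1-(2-methoxyethenyl)-1-[side chain as in 15]cyclohex-4-en-6-one (C3 epimers) | COC=C[C@@]1(C/C=C(\C)CC/C=C(\C)CC/C=C(\C)[C@H](O[Si](CC)(CC)CC)[C@H](O[Si](CC)(CC)CC)C=C(C)C)CC(O)C=CC1=O
F6 | step 2 | (2E,6E,10E,12S,13R)-13-[(diisopropylamino)dimethylsilyl]-12-hydroxy-3,7,11-trimethylpentadeca-2,6,10,14-tetraen-1-yl acetate (anti) | CC(=O)OC/C=C(\C)CC/C=C(\C)CC/C=C(\C)[C@H](O)[C@H]([Si](C)(C)N(C(C)C)C(C)C)C=C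
F7 | step 2 | (2E,6E,10E,12S,13R)-12,13-dihydroxy-3,7,11-trimethylpentadeca-2,6,10,14-tetraen-1-yl acetate | CC(=O)OC/C=C(\C)CC/C=C(\C)CC/C=C(\C)[C@H](O)[C@H](O)C=C
F8 | step 2 | (2E,6E,10E,12S,13R)-12,13-dihydroxy-3,7,11,15-tetramethylhexadeca-2,6,10,14-tetraen-1-yl acetate | CC(=O)OC/C=C(\C)CC/C=C(\C)CC/C=C(\C)[C@H](O)[C@H](O)C=C(C)C
F9 | step 15 | methyl 2-[(1R)-3,6-dioxo-1-[(2E,6E,10E,12S,13R)-3,7,11,15-tetramethyl-12,13-bis(triethylsilyloxy)hexadeca-2,6,10,14-tetraen-1-yl]cyclohex-4-en-1-yl]acetate | COC(=O)C[C@@]1(C/C=C(\C)CC/C=C(\C)CC/C=C(\C)[C@H](O[Si](CC)(CC)CC)[C@H](O[Si](CC)(CC)CC)C=C(C)C)CC(=O)C=CC1=O
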